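The eight-membered ring C (C1, C2, C6, C7, C8, C17, C18, C19) is disconnected at C17–C18. Because C7 carries oxygen and C1=C2 is unsaturated, every atom of this ring can be made trigonal: the ring is a 3-oxido-octatetraene, C17=C8–C7(O−)=C6–C2=C1–C19=C18, whose central diene ring D holds s-cis. Remote enolisation of a cross-conjugated trienone (a trans-decalin vinyl ketone of a pulegone-derived cyclopentene) triggers conrotatory 8π ring closure at C17–C18. This sets C17 and leaves the C7/C8 enolate for in-flask methylation (quaternary C8). One dissolving-metal operation on the resulting dienone then installs the C1=C2 alkene, C6–H and the C7 carbinol.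

Key step: step 12

Numbering used for the target and all intermediates: C1 (alkene carbon bearing methyl C20), C2 (alkene carbon shared by rings C and D), C3 and C4 (CH2), C5 (CH bearing methyl C21), C6 (C/D ring-fusion CH), C7 (carbinol carbon), C8 (quaternary, methyl C22), C9 and C10 (CH2), C11 (quaternary, methyl C23), C12 and C13 (CH2), C14 (CMe2), C15 (CH2), C16 (A/B ring-fusion CH), C17 (B/C ring-fusion CH), C18 and C19 (CH2). Ring A = C11–C16; ring B = C8–C11, C16, C17; ring C as above; ring D = C2–C6. The β face is the face of ring B that carries H16 and the C22 methyl group. Target descriptors in this numbering: 1Z, 5S, 6S, 7R, 8S, 11S, 16S, 17S.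

Remark: compounds 1, 3, 4, 12, 17 and 19 are taken as commercial, and the facial sense of step 2 is assumed to follow the parent 2-methylcyclohexanone case.

Step 1
Reactants: 1 3,3-dimethylcyclohexan-1-one
Product: 2 2,5,5-trimethylcyclohexan-1-one (racemic)
Conditions: LiN(i-Pr)2, THF, −78 °C; MeI, −78 → 0 °C
Reagents that add atoms: methyl iodide, CI
Why: Kinetic deprotonation should occur at the α-methylene remote from the quaternary carbon and the enolate is C-methylated (ketone enolate alkylation); the new centre is racemic and is corrected in step 2.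

Step 2
Reactants: 2 2,5,5-trimethylcyclohexan-1-one, 3 (R)-1-phenylethan-1-amine, 4 but-3-en-2-one
Product: 7 (S)-2,5,5-trimethyl-2-(3-oxobutyl)cyclohexan-1-one, via ketimine 5 (not isolated), via Michael-adduct imine 6 (not isolated)
Conditions: 3, TsOH (cat.), toluene, reflux (water separator); then 4, THF, 40 °C; then 20% aq AcOH, rt
Reagents that add atoms: water, O
Why: Deracemising Michael addition: the imine reacts through its more substituted secondary enamine, which should add to the enone on the face away from the phenyl group of the (R)-auxiliary and so fix the quaternary centre C11 as (S) (the parent ketone with the (S)-amine gives the (R) series); hydrolysis returns the auxiliary.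

Step 3
Reactants: 7 (S)-2,5,5-trimethyl-2-(3-oxobutyl)cyclohexan-1-one
Product: 8 (S)-4a,7,7-trimethyl-4,4a,5,6,7,8-hexahydronaphthalen-2(3H)-one
Conditions: NaOMe, MeOH, rt → reflux
Reagents that add atoms: none
Why: Intramolecular aldol condensation completes the Robinson annulation without touching the quaternary stereocentre.

Step 4
Reactants: 8 (S)-4a,7,7-trimethyl-4,4a,5,6,7,8-hexahydronaphthalen-2(3H)-one
Product: 10 (4aS,8aS)-4a,7,7-trimethyl-3,4,4a,5,6,7,8,8a-octahydronaphthalen-2-yl trifluoromethanesulfonate, via lithium enolate 9 (not isolated)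
Conditions: Li, NH3/THF, t-BuOH (1 equiv), −78 °C; NH3 removed; PhNTf2, THF, 0 °C → rt
Reagents that add atoms: N-phenyl-bis(trifluoromethanesulfonimide), O=S(=O)(N(c1ccccc1)S(=O)(=O)C(F)(F)F)C(F)(F)F
Why: Birch-type enone reduction protonates the β-carbon axially, giving the trans ring fusion (H16 anti to the C23 methyl), and leaves the regiodefined C8=C17 enolate, which is O-sulfonylated (reductive enolate trapping).

Step 5
Reactants: 10 (4aS,8aS)-4a,7,7-trimethyl-3,4,4a,5,6,7,8,8a-octahydronaphthalen-2-yl trifluoromethanesulfonate
Product: 11 trimethyl[(4aS,8aS)-4a,7,7-trimethyl-3,4,4a,5,6,7,8,8a-octahydronaphthalen-2-yl]stannane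
Conditions: Me3SnSnMe3, Pd(PPh3)4 (cat.), LiCl, THF, 60 °C
Reagents that add atoms: hexamethylditin, C[Sn](C)(C)[Sn](C)(C)C
Why: Palladium-catalysed stannylation of an enol triflate (oxidative addition, Sn–Sn transmetalation, reductive elimination) should give the vinylstannane with the alkene position and both stereocentres unchanged.

Step 6
Reactants: 12 (S)-(−)-pulegone
Product: 14 methyl (5S)-5-methyl-2-(propan-2-ylidene)cyclopentane-1-carboxylate (mixture of C1 epimers), via pulegone dibromide 13 (not isolated)
Conditions: Br2, Et2O, 0 °C; then NaOMe, MeOH, reflux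
Reagents that add atoms: sodium methoxide, C[O-].[Na+]
Why: Favorskii ring contraction of the α,α′-dibromoketone with methoxide, followed by loss of HBr, gives the pulegenate; the methyl-bearing centre (later C5) is untouched and the epimeric ester carbon becomes sp2 in step 8.

Step 7
Reactants: 14 methyl (5S)-5-methyl-2-(propan-2-ylidene)cyclopentane-1-carboxylate
Product: 15 methyl (2S)-2-methyl-5-oxocyclopentane-1-carboxylate
Conditions: O3, CH2Cl2/MeOH, −78 °C; Me2S, −78 °C → rt
Reagents that add atoms: ozone, [O-][O+]=O
Why: Ozonolysis with reductive work-up cleaves the tetrasubstituted exocyclic alkene to the ring ketone and acetone.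

Step 8
Reactants: 15 methyl (2S)-2-methyl-5-oxocyclopentane-1-carboxylate
Product: 16 methyl (5S)-5-methyl-2-(trifluoromethanesulfonyloxy)cyclopent-1-ene-1-carboxylate
Conditions: NaH, THF, 0 °C; PhNTf2, 0 °C → rt
Reagents that add atoms: N-phenyl-bis(trifluoromethanesulfonimide), O=S(=O)(N(c1ccccc1)S(=O)(=O)C(F)(F)F)C(F)(F)F
Why: The β-keto ester enolate is O-sulfonylated to the cyclic β-triflyloxy enoate (enol triflate formation), which also removes the epimerisable centre.

Step 9
Reactants: 16 methyl (5S)-5-methyl-2-(trifluoromethanesulfonyloxy)cyclopent-1-ene-1-carboxylate, 17 (Z)-but-2-en-2-ylboronic acid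
Product: 18 methyl (5S)-2-[(E)-but-2-en-2-yl]-5-methylcyclopent-1-ene-1-carboxylate
Conditions: Pd(PPh3)4 (cat.), K3PO4, 1,4-dioxane/H2O, 80 °C
Reagents that add atoms: none
Why: Suzuki–Miyaura coupling of the vinyl triflate with the alkenylboronic acid proceeds with retention of alkene geometry (the geometry is erased in step 12).

Step 10
Reactants: 18 methyl (5S)-2-[(E)-but-2-en-2-yl]-5-methylcyclopent-1-ene-1-carboxylate, 19 N,O-dimethylhydroxylamine hydrochloride
Product: 20 (5S)-2-[(E)-but-2-en-2-yl]-N-methoxy-N,5-dimethylcyclopent-1-ene-1-carboxamide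
Conditions: i-PrMgCl (3 equiv), THF, −20 → 0 °C
Reagents that add atoms: none
Why: The magnesium amide of the hydroxylamine converts the ester into the Weinreb amide (aminolysis), so that step 11 stops at the ketone.

Step 11
Reactants: 11 trimethyl[(4aS,8aS)-4a,7,7-trimethyl-3,4,4a,5,6,7,8,8a-octahydronaphthalen-2-yl]stannane, 20 (5S)-2-[(E)-but-2-en-2-yl]-N-methoxy-N,5-dimethylcyclopent-1-ene-1-carboxamide
Product: 22 [(4aS,8aS)-4a,7,7-trimethyl-3,4,4a,5,6,7,8,8a-octahydronaphthalen-2-yl]{(5S)-2-[(E)-but-2-en-2-yl]-5-methylcyclopent-1-en-1-yl}methanone, via vinyllithium 21 (not isolated)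
Conditions: MeLi, THF, −78 → −40 °C; then 20, −78 → 0 °C; aq NH4Cl
Reagents that add atoms: none
Why: Tin–lithium exchange gives the vinyllithium, which should add once to the Weinreb amide through the chelated tetrahedral intermediate (Weinreb ketone synthesis) to form the C7–C8 bond of the cross-conjugated trienone.

Step 12
Reactants: 22 [(4aS,8aS)-4a,7,7-trimethyl-3,4,4a,5,6,7,8,8a-octahydronaphthalen-2-yl]{(5S)-2-[(E)-but-2-en-2-yl]-5-methylcyclopent-1-en-1-yl}methanone
Product: 25 (5S,8S,11S,16S,17S)-C8-methylated tetracyclic 1(19),2(6)-dien-7-one, via open potassium trienolate 23 (not isolated), via cyclised potassium enolate 24 (not isolated)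
Conditions: KN(SiMe3)2 (1.1 equiv), THF, −78 → 0 °C; then MeI, −78 → −20 °C
Reagents that add atoms: methyl iodide, CI
Why: Proposed new method: KN(SiMe3)2 removes a hydrogen from the C18 methyl group (ε to the carbonyl) to give the fully conjugated trienolate 23, a 3-oxido-octatetraene C17=C8–C7(O−)=C6–C2=C1–C19=C18 whose helical form closes by thermal conrotatory 8π electrocyclisation to the cyclooctatrienolate 24; the closest known reactions are the 8π closures of neutral (Z,Z)-tetraenes and the eight-electron closure of heptatrienyl anions, an enolate-triggered closure of this substrate class being undocumented. Ring C is closed in the pericyclic 8π conrotatory mode at C17–C18, with ring D holding the central C6–C2 diene s-cis and only hydrogen atoms pointing into the helix. C17 is fixed by the sense of the helix: C18 can reach C17 only on the β face, because the axial C23 methyl group on C11 (1,3 to C17) shields the α face. The closure leaves the C7/C8 enolate regiospecifically and methyl iodide should enter C8 on the β (axial) face, the only approach that keeps C7 equatorial on the chair of ring B and the C7–C8–C17–C18 torsion on the side imposed by the closed ring (trans B/C fusion); this is the least secure stereochemical point, since equatorial attack on the exocyclic enolate would give the cis-fused epimer. The step needs ε- over γ-enolisation (C3–H) and closure before alkylation: the enolates interconvert by proton transfer and by rotation about the weakened C7–C6 and C2–C1 bonds at 0 °C, only 23 can cyclise, and methyl iodide is added after closure.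

Step 13
Reactants: 25 (5S,8S,11S,16S,17S)-C8-methylated tetracyclic 1(19),2(6)-dien-7-one
Product: 28 target alcohol CNP0399382.1, via lithium dienolate 26 (not isolated), via β,γ-unsaturated ketone 27 (not isolated)
Conditions: Li (excess), NH3/THF, −78 °C; then EtOH, −78 → −33 °C; NH4Cl
Reagents that add atoms: none
Why: Dissolving-metal reduction of the linear dienone adds hydrogen at C19 to give dienolate 26 (1,6-reduction), ethanol should protonate C6 kinetically at the α-carbon on the face anti to the adjacent C21 methyl (6S, leaving the tetrasubstituted C1=C2 alkene out of conjugation), and ketone 27 is reduced at once by the remaining lithium to the thermodynamically preferred (7R) alcohol, whose hydroxyl avoids the syn-pentane contact with C18.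

Compound list
1 | 3,3-dimethylcyclohexan-1-one | CC1(C)CCCC(=O)C1 | starting material
2 | 2,5,5-trimethylcyclohexan-1-one (racemic) | CC1CCC(C)(C)CC1=O | intermediate
3 | (R)-1-phenylethan-1-amine | C[C@@H](N)c1ccccc1 | starting material
4 | but-3-en-2-one | CC(=O)C=C | starting material
5 | ketimine of 2 with 3 (not isolated) | CC1CCC(C)(C)CC1=N[C@H](C)c1ccccc1 | intermediate
6 | Michael-adduct imine (not isolated) | CC(=O)CC[C@]1(C)CCC(C)(C)CC1=N[C@H](C)c1ccccc1 | intermediate
7 | (S)-2,5,5-trimethyl-2-(3-oxobutyl)cyclohexan-1-one | CC(=O)CC[C@]1(C)CCC(C)(C)CC1=O | intermediate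
8 | (S)-4a,7,7-trimethyl-4,4a,5,6,7,8-hexahydronaphthalen-2(3H)-one | O=C1C=C2CC(C)(C)CC[C@@]2(C)CC1 | intermediate
9 | lithium (4aS,8aS)-4a,7,7-trimethyl-3,4,4a,5,6,7,8,8a-octahydronaphthalen-2-olate (not isolated) | [Li+].[O-]C1=C[C@@H]2CC(C)(C)CC[C@@]2(C)CC1 | intermediate
10 | (4aS,8aS)-4a,7,7-trimethyl-3,4,4a,5,6,7,8,8a-octahydronaphthalen-2-yl trifluoromethanesulfonate | O=S(=O)(OC1=C[C@@H]2CC(C)(C)CC[C@@]2(C)CC1)C(F)(F)F | intermediate
11 | trimethyl[(4aS,8aS)-4a,7,7-trimethyl-3,4,4a,5,6,7,8,8a-octahydronaphthalen-2-yl]stannane | C[Sn](C)(C)C1=C[C@@H]2CC(C)(C)CC[C@@]2(C)CC1 | intermediate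
12 | (S)-(−)-pulegone | C[C@H]1CCC(=C(C)C)C(=O)C1 | starting material
13 | pulegone dibromide, (5S)-2-bromo-2-(2-bromopropan-2-yl)-5-methylcyclohexan-1-one (not isolated) | C[C@H]1CCC(Br)(C(C)(C)Br)C(=O)C1 | intermediate
14 | methyl (5S)-5-methyl-2-(propan-2-ylidene)cyclopentane-1-carboxylate (C1 epimers) | COC(=O)C1[C@@H](C)CCC1=C(C)C | intermediate
15 | methyl (2S)-2-methyl-5-oxocyclopentane-1-carboxylate (C1 epimers) | COC(=O)C1[C@@H](C)CCC1=O | intermediate
16 | methyl (5S)-5-methyl-2-(trifluoromethanesulfonyloxy)cyclopent-1-ene-1-carboxylate | COC(=O)C1=C(OS(=O)(=O)C(F)(F)F)CC[C@@H]1C | intermediate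
17 | (Z)-but-2-en-2-ylboronic acid | C/C=C(\C)B(O)O | starting material
18 | methyl (5S)-2-[(E)-but-2-en-2-yl]-5-methylcyclopent-1-ene-1-carboxylate | COC(=O)C1=C(/C(C)=C/C)CC[C@@H]1C | intermediate
19 | N,O-dimethylhydroxylamine hydrochloride | CNOC.Cl | starting material
20 | (5S)-2-[(E)-but-2-en-2-yl]-N-methoxy-N,5-dimethylcyclopent-1-ene-1-carboxamide | CON(C)C(=O)C1=C(/C(C)=C/C)CC[C@@H]1C | intermediate
21 | [(4aR,8aS)-4a,7,7-trimethyl-3,4,4a,5,6,7,8,8a-octahydronaphthalen-2-yl]lithium (not isolated) | [Li]C1=C[C@@H]2CC(C)(C)CC[C@@]2(C)CC1 | intermediate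
22 | cross-conjugated trienone (decalinyl cyclopentenyl ketone) | O=C(C1=C[C@@H]2CC(C)(C)CC[C@@]2(C)CC1)C3=C(/C(C)=C/C)CC[C@@H]3C | intermediate
23 | open potassium trienolate, 3-oxido-octatetraene (not isolated) | [K+].[O-]/C(C1=C[C@@H]2CC(C)(C)CC[C@@]2(C)CC1)=C3/C(=C(/C)C=C)CC[C@@H]3C | intermediate
24 | cyclised potassium enolate, C7/C8 enolate with ring C closed (not isolated) | [K+].C/C1=C/C[C@H]2[C@@H]3CC(C)(C)CC[C@@]3(C)CC/C2=C(\[O-])C4=C1CC[C@@H]4C | intermediate
25 | (5S,8S,11S,16S,17S)-C8-methylated tetracyclic 1(19),2(6)-dien-7-one | C/C1=C/C[C@H]2[C@@H]3CC(C)(C)CC[C@@]3(C)CC[C@]2(C)C(=O)C4=C1CC[C@@H]4C | intermediate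
26 | lithium dienolate, O–C7=C6–C2=C1 (not isolated) | [Li+].C/C1=C2\CC[C@H](C)/C2=C(\[O-])[C@@]2(C)CC[C@]3(C)CCC(C)(C)C[C@H]3[C@@H]2CC1 | intermediate
27 | (5S,6S,8S,11S,16S,17S)-β,γ-unsaturated 7-ketone (not isolated) | C/C1=C2\CC[C@H](C)[C@@H]2C(=O)[C@@]2(C)CC[C@]3(C)CCC(C)(C)C[C@H]3[C@@H]2CC1 | intermediate
28 | target alcohol CNP0399382.1 (1Z,5S,6S,7R,8S,11S,16S,17S) | C/C1=C2\CC[C@H](C)[C@@H]2[C@@H](O)[C@@]2(C)CC[C@]3(C)CCC(C)(C)C[C@H]3[C@@H]2CC1 | target

Total step count: 13. Longest linear sequence: 8 steps (steps 1–5, 11, 12, 13; the pulegone branch, steps 6–13, is equally long).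

Steps most likely to fail

Step 12 (Proposed new method). Three processes may fail:
- Kinetic γ-deprotonation at C3, or slow closure, would let methyl iodide trap the open trienolate.
- The cyclooctatrienolate may close further by a 6π process (C8–C19).
- Methyl iodide may attack the α (equatorial) face of C8, which would give the cis B/C fusion; this is the weakest stereochemical point of the route.

Fallback with known chemistry, setting out from 22 and returning at 25: soft enolisation with Me3SiOTf/Et3N (CH2Cl2, −78 → 0 °C) should give the neutral trimethylsilyl trienol ether F1. Warmed in toluene (40–60 °C, with brief irradiation if the enol-ether geometric isomers must be interconverted), it should undergo the established thermal conrotatory 8π closure of a tetraene to the cyclic trimethylsilyl enol ether F2, which is isolated. MeLi (THF, 0 °C) then regenerates the C7/C8 lithium enolate regiospecifically and MeI gives 25. Ring closure and alkylation are thus decoupled, and counter-ion and additives for the methylation can be varied independently. This fallback does not by itself correct the facial selectivity.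

Step 13. The β,γ-unsaturated ketone may be conjugated by base before its carbonyl is reduced, which would lead to over-reduction. Protonation at C6 may occur on the wrong face, or the C7 epimer may form. Fallback, setting out from 25 and returning at 28: after the lithium/ammonia 1,6-reduction the dienolate is silylated (ammonia removed, Me3SiCl/Et3N, THF) to the trimethylsilyl dienol ether F3, which is isolated. Low-temperature protodesilylation (Bu4NF/AcOH, THF, −78 °C) then delivers the C6 proton under kinetic control to give 27, now isolated. Ketone 27 is reduced in a separate electron-transfer step with samarium diiodide (SmI2, H2O, Et3N, THF), which should also favour the more stable (7R) alcohol 28.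

Step 11. Acyl substitution at the shielded, fully substituted Weinreb amide may be slow, and the vinyllithium may instead deprotonate the C18 methyl or C3 methylene hydrogens. Fallback, setting out from 18 and returning at 22: saponification (LiOH, THF/MeOH/H2O, 50 °C) gives the carboxylic acid F4, and oxalyl chloride with catalytic DMF converts it into the acid chloride F5. Palladium-catalysed acylative Stille coupling of F5 with stannane 11 (Pd2(dba)3, tri(2-furyl)phosphine, THF, 50 °C) should give 22 without an organolithium reagent.

Further compounds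
F1 | step 12 | trimethylsilyl trienol ether of 22 (open tetraene) | C[Si](C)(C)O/C(C1=C[C@@H]2CC(C)(C)CC[C@@]2(C)CC1)=C3/C(=C(/C)C=C)CC[C@@H]3C
F2 | step 12 | cyclic trimethylsilyl enol ether (ring C closed, C7/C8 enol ether) | C/C1=C/C[C@H]2[C@@H]3CC(C)(C)CC[C@@]3(C)CC/C2=C(\O[Si](C)(C)C)C4=C1CC[C@@H]4C
F3 | step 13 | trimethylsilyl dienol ether of 26 | C/C1=C2\CC[C@H](C)/C2=C(\O[Si](C)(C)C)[C@@]2(C)CC[C@]3(C)CCC(C)(C)C[C@H]3[C@@H]2CC1
F4 | step 11 | (5S)-2-[(E)-but-2-en-2-yl]-5-methylcyclopent-1-ene-1-carboxylic acid | OC(=O)C1=C(/C(C)=C/C)CC[C@@H]1C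
F5 | step 11 | (5S)-2-[(E)-but-2-en-2-yl]-5-methylcyclopent-1-ene-1-carbonyl chloride | ClC(=O)C1=C(/C(C)=C/C)CC[C@@H]1C
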